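**Retrosynthetic overview**

1. Target 16 ⇒ global desilylation of 15. Ring A (dihydrofuran: O1, C2, C3, C3a, C7a) is closed last, through O1–C7a, from the racemic ketone 13 by asymmetric transfer hydrogenation with dynamic kinetic resolution followed in the same flask by alkoxide addition–elimination.
2. Enabling feature: C7a is C4 of the fused pyranone ring B, the β-carbon of a vinylogous ester (O=C4–C3a=C7a–OMe) five atoms from the oxygen on C2. C3–H sits between the aryl ketone and the two pyranone rings B and C, so C3 racemises fast and the ketone can be resolved dynamically.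
3. Ketone 13 ⇐ vinylogous aldol addition of the bridging CH2 of bis(pyranonyl)methane 10 to aldehyde 11 (C2–C3 bond), then oxidation.
4. 10 ⇐ Knoevenagel/Hantzsch reductive alkylation joining C3a of ring B (styrylpyranone 7) to the ring-C aldehyde 4 (C3–C3a bond), then O-methylation at C7a.
5. Rings B and C both come intact from 4-hydroxy-6-methyl-2H-pyran-2-one (1); ring A is the only ring formed.

Key step: step 9

Assumption: the silylated aldehydes 5 and 11 are catalogue compounds and are taken as starting materials.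
Abbreviations and locants: TBS = tert-butyldimethylsilyl; TMSE = 2-(trimethylsilyl)ethyl; furo[3,2-c]pyran-4-one locants are O1, C2, C3, C3a, C4(=O), O5, C6, C7, C7a.

Step 1
Reactants: 1 4-hydroxy-6-methyl-2H-pyran-2-one; 2 2-(trimethylsilyl)ethanol
Product: 3 6-methyl-4-[2-(trimethylsilyl)ethoxy]-2H-pyran-2-one
Conditions: PPh3, DIAD, THF, 0 → 25 °C
Reagents that add atoms: none
Why: Mitsunobu O-alkylation, in which the acidic 4-OH (a vinylogous carboxylic acid) is the pronucleophile and is alkylated on O4, giving a ring-C oxygen mask that survives strong base and is later removed by fluoride.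

Step 2
Reactants: 3 6-methyl-4-[2-(trimethylsilyl)ethoxy]-2H-pyran-2-one
Product: 4 2-oxo-4-[2-(trimethylsilyl)ethoxy]-2H-pyran-6-carbaldehyde
Conditions: SeO2, 1,4-dioxane, 160 °C, sealed tube
Reagents that add atoms: selenium dioxide, O=[Se]=O
Why: Riley-type selenium dioxide oxidation of the 6-methyl group, which is activated as the vinylogous α-position of the lactone, should stop at the aldehyde as it does for the 4-methoxy analogue.

Step 3
Reactants: 1 4-hydroxy-6-methyl-2H-pyran-2-one; 5 4-[(tert-butyldimethylsilyl)oxy]benzaldehyde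
Product: 6 6-{2-[4-(TBS-oxy)phenyl]-2-hydroxyethyl}-4-hydroxy-2H-pyran-2-one (racemic)
Conditions: LiN(iPr)2 (3 equiv), THF, −78 °C; then 5; 1 M HCl
Reagents that add atoms: none
Why: Vinylogous aldol addition of the O,C-dianion of 1, whose 6-CH2 carbanion (not the delocalised 4-oxide) adds to the non-enolisable aldehyde; the carbinol centre is racemic and is erased in step 4.

Step 4
Reactants: 6 6-{2-[4-(TBS-oxy)phenyl]-2-hydroxyethyl}-4-hydroxy-2H-pyran-2-one
Product: 7 4-hydroxy-6-{(E)-2-[4-(TBS-oxy)phenyl]ethenyl}-2H-pyran-2-one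
Conditions: TsOH·H2O (cat.), toluene, 80 °C
Reagents that add atoms: none
Why: Acid-catalysed E1 dehydration through the benzylic cation stabilised by the para-silyloxy group should give the conjugated styryl unit as the thermodynamic E isomer.

Step 5
Reactants: 7 4-hydroxy-6-{(E)-2-[4-(TBS-oxy)phenyl]ethenyl}-2H-pyran-2-one; 4 2-oxo-4-[2-(trimethylsilyl)ethoxy]-2H-pyran-6-carbaldehyde
Product: 9 4-hydroxy-3-{[2-oxo-4-(TMSE-oxy)-2H-pyran-6-yl]methyl}-6-{(E)-2-[4-(TBS-oxy)phenyl]ethenyl}-2H-pyran-2-one, via alkylidene-dione 8 (not isolated)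
Conditions: L-proline (20 mol%), Hantzsch ester (diethyl 2,6-dimethyl-1,4-dihydropyridine-3,5-dicarboxylate, 1.1 equiv), CH2Cl2, 25 °C
Reagents that add atoms: none
Why: Three-component reductive alkylation, in which proline-catalysed Knoevenagel condensation at C3 of the 4-hydroxypyranone gives 8 and hydride transfer from the Hantzsch ester reduces this electron-poor alkene before a second pyranone can add, so only C-monoalkylation results.

Step 6
Reactants: 9 4-hydroxy-3-{[2-oxo-4-(TMSE-oxy)-2H-pyran-6-yl]methyl}-6-{(E)-2-[4-(TBS-oxy)phenyl]ethenyl}-2H-pyran-2-one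
Product: 10 4-methoxy-3-{[2-oxo-4-(TMSE-oxy)-2H-pyran-6-yl]methyl}-6-{(E)-2-[4-(TBS-oxy)phenyl]ethenyl}-2H-pyran-2-one
Conditions: Me2SO4, K2CO3, acetone, 40 °C
Reagents that add atoms: dimethyl sulfate, COS(=O)(=O)OC
Why: Williamson-type O-methylation of the 4-oxide (the only site deprotonated by carbonate) should give the 4-methoxy-2-pyranone as it does for lactone 1, which makes C7a the β-carbon of a vinylogous ester with a leaving group of moderate ability.

Step 7
Reactants: 10 4-methoxy-3-{[2-oxo-4-(TMSE-oxy)-2H-pyran-6-yl]methyl}-6-{(E)-2-[4-(TBS-oxy)phenyl]ethenyl}-2H-pyran-2-one; 11 3,4-bis[(tert-butyldimethylsilyl)oxy]benzaldehyde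
Product: 12 3-{2-[3,4-bis(TBS-oxy)phenyl]-2-hydroxy-1-[2-oxo-4-(TMSE-oxy)-2H-pyran-6-yl]ethyl}-4-methoxy-6-{(E)-2-[4-(TBS-oxy)phenyl]ethenyl}-2H-pyran-2-one (mixture of all stereoisomers)
Conditions: LiN(SiMe3)2 (1.1 equiv), THF, −78 °C; then 11; AcOH, −78 °C
Reagents that add atoms: none
Why: Vinylogous aldol addition of the lithiated bridging CH2 (the only acidic sp3 C–H) to the aldehyde; the cold acidic quench stops the aldolate before it can close onto C7a, and the stereoisomer mixture does not matter because C2 is erased in step 8 and both centres are set in step 9.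

Step 8
Reactants: 12 3-{2-[3,4-bis(TBS-oxy)phenyl]-2-hydroxy-1-[2-oxo-4-(TMSE-oxy)-2H-pyran-6-yl]ethyl}-4-methoxy-6-{(E)-2-[4-(TBS-oxy)phenyl]ethenyl}-2H-pyran-2-one
Product: 13 3-{2-[3,4-bis(TBS-oxy)phenyl]-2-oxo-1-[2-oxo-4-(TMSE-oxy)-2H-pyran-6-yl]ethyl}-4-methoxy-6-{(E)-2-[4-(TBS-oxy)phenyl]ethenyl}-2H-pyran-2-one (racemic)
Conditions: Dess–Martin periodinane, CH2Cl2, 0 °C; used directly
Reagents that add atoms: none
Why: Dess–Martin oxidation of the secondary benzylic alcohol under non-basic conditions should give the aryl ketone without generating the enolate that could attack C7a.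

Step 9
Reactants: 13 3-{2-[3,4-bis(TBS-oxy)phenyl]-2-oxo-1-[2-oxo-4-(TMSE-oxy)-2H-pyran-6-yl]ethyl}-4-methoxy-6-{(E)-2-[4-(TBS-oxy)phenyl]ethenyl}-2H-pyran-2-one
Product: 15 (2S,3S)-2-[3,4-bis(TBS-oxy)phenyl]-6-{(E)-2-[4-(TBS-oxy)phenyl]ethenyl}-3-[2-oxo-4-(TMSE-oxy)-2H-pyran-6-yl]-2,3-dihydro-4H-furo[3,2-c]pyran-4-one, via (1S,2S)-alcohol 14 (not isolated)
Conditions: RuCl[(S,S)-TsDPEN](p-cymene) (2 mol%), HCO2H/Et3N 5:2 (1.5 equiv HCO2H), MeCN, 30 °C; then DBU (1 equiv), 4 Å MS, 40 °C, same flask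
Reagents that add atoms: none
Why: The C3–H of 13 lies between the aryl ketone and the pyranone rings B and C and is exchanged rapidly by Et3N, so the two enantiomers of 13 interconvert while the (S,S)-configured ruthenium hydride delivers H to the carbonyl face that gives the (S)-carbinol at C2 (the sense known for aryl ketones, aryl group against the η6-arene); this is a Noyori–Ikariya asymmetric transfer hydrogenation run as a dynamic kinetic resolution, the reaction type known for racemic α-aryl aryl ketones. C3 is set by substrate matching: hydride passes the small C3–H with the ortho,ortho-disubstituted ring-B pyranone anti (Felkin–Anh), which pairs (S) at C2 with (S) at C3 in 14. DBU then generates the C2 alkoxide, which adds to C7a of ring B and expels methoxide (addition–elimination at a vinylogous ester, the reaction type known for 4-alkoxy- and 4-sulfonyloxy-2-pyranones; 5-exo-trig on the C7a=O(+)Me resonance form, formally 5-endo on C3a=C7a), closing ring A through O1–C7a without touching either stereocentre, so (1S,2S)-14 should give trans-(2S,3S)-15. The step needs three selectivities: C=O over the styryl and pyranone C=C bonds (outer-sphere hydride transfer is carbonyl-selective); ring B over ring C (only C7a is within reach of the alkoxide, and attack at the ring-B lactone carbonyl is reversible whereas methoxide loss, driven by the sieves, is not); and no O-cyclisation of the enol of 13 to the furan (the acidic formate medium keeps the enolate concentration low and methoxide is a poor leaving group).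

Step 10
Reactants: 15 (2S,3S)-2-[3,4-bis(TBS-oxy)phenyl]-6-{(E)-2-[4-(TBS-oxy)phenyl]ethenyl}-3-[2-oxo-4-(TMSE-oxy)-2H-pyran-6-yl]-2,3-dihydro-4H-furo[3,2-c]pyran-4-one
Product: 16 (2S,3S)-2-(3,4-dihydroxyphenyl)-3-(4-hydroxy-2-oxo-2H-pyran-6-yl)-6-[(E)-2-(4-hydroxyphenyl)ethenyl]-2,3-dihydro-4H-furo[3,2-c]pyran-4-one
Conditions: Bu4NF (5 equiv), AcOH (5 equiv), THF, 0 → 25 °C
Reagents that add atoms: none
Why: Fluoride-induced desilylation cleaves the three aryl silyl ethers at silicon and fragments the TMSE ether by β-elimination, while the acetic acid buffer keeps the phenols and the ring-C enol protonated so that no phenoxide can expel the ring-B oxygen from C2; neither stereocentre is touched.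

**Compound list**

1 | 4-hydroxy-6-methyl-2H-pyran-2-one | Cc1cc(O)cc(=O)o1 | starting material
2 | 2-(trimethylsilyl)ethanol | C[Si](C)(C)CCO | starting material
3 | 6-methyl-4-[2-(trimethylsilyl)ethoxy]-2H-pyran-2-one | Cc1cc(OCC[Si](C)(C)C)cc(=O)o1 | intermediate
4 | 2-oxo-4-[2-(trimethylsilyl)ethoxy]-2H-pyran-6-carbaldehyde | O=Cc1cc(OCC[Si](C)(C)C)cc(=O)o1 | intermediate
5 | 4-[(tert-butyldimethylsilyl)oxy]benzaldehyde | O=Cc1ccc(O[Si](C)(C)C(C)(C)C)cc1 | starting material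
6 | 6-{2-[4-(TBS-oxy)phenyl]-2-hydroxyethyl}-4-hydroxy-2H-pyran-2-one (racemic) | OC(Cc1cc(O)cc(=O)o1)c1ccc(O[Si](C)(C)C(C)(C)C)cc1 | intermediate
7 | 4-hydroxy-6-{(E)-2-[4-(TBS-oxy)phenyl]ethenyl}-2H-pyran-2-one | O=c1cc(O)cc(/C=C/c2ccc(O[Si](C)(C)C(C)(C)C)cc2)o1 | intermediate
8 | 3-{[2-oxo-4-(TMSE-oxy)-2H-pyran-6-yl]methylidene}-6-{(E)-2-[4-(TBS-oxy)phenyl]ethenyl}-2H-pyran-2,4(3H)-dione (not isolated) | O=C1OC(/C=C/c2ccc(O[Si](C)(C)C(C)(C)C)cc2)=CC(=O)C1=Cc1cc(OCC[Si](C)(C)C)cc(=O)o1 | intermediate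
9 | 4-hydroxy-3-{[2-oxo-4-(TMSE-oxy)-2H-pyran-6-yl]methyl}-6-{(E)-2-[4-(TBS-oxy)phenyl]ethenyl}-2H-pyran-2-one | O=c1oc(/C=C/c2ccc(O[Si](C)(C)C(C)(C)C)cc2)cc(O)c1Cc1cc(OCC[Si](C)(C)C)cc(=O)o1 | intermediate
10 | 4-methoxy-3-{[2-oxo-4-(TMSE-oxy)-2H-pyran-6-yl]methyl}-6-{(E)-2-[4-(TBS-oxy)phenyl]ethenyl}-2H-pyran-2-one | O=c1oc(/C=C/c2ccc(O[Si](C)(C)C(C)(C)C)cc2)cc(OC)c1Cc1cc(OCC[Si](C)(C)C)cc(=O)o1 | intermediate
11 | 3,4-bis[(tert-butyldimethylsilyl)oxy]benzaldehyde | O=Cc1ccc(O[Si](C)(C)C(C)(C)C)c(O[Si](C)(C)C(C)(C)C)c1 | starting material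
12 | 3-{2-[3,4-bis(TBS-oxy)phenyl]-2-hydroxy-1-[2-oxo-4-(TMSE-oxy)-2H-pyran-6-yl]ethyl}-4-methoxy-6-{(E)-2-[4-(TBS-oxy)phenyl]ethenyl}-2H-pyran-2-one (mixture of all stereoisomers) | OC(c1ccc(O[Si](C)(C)C(C)(C)C)c(O[Si](C)(C)C(C)(C)C)c1)C(c1cc(OCC[Si](C)(C)C)cc(=O)o1)c1c(OC)cc(/C=C/c2ccc(O[Si](C)(C)C(C)(C)C)cc2)oc1=O | intermediate
13 | 3-{2-[3,4-bis(TBS-oxy)phenyl]-2-oxo-1-[2-oxo-4-(TMSE-oxy)-2H-pyran-6-yl]ethyl}-4-methoxy-6-{(E)-2-[4-(TBS-oxy)phenyl]ethenyl}-2H-pyran-2-one (racemic, C–H centre labile) | O=C(c1ccc(O[Si](C)(C)C(C)(C)C)c(O[Si](C)(C)C(C)(C)C)c1)C(c1cc(OCC[Si](C)(C)C)cc(=O)o1)c1c(OC)cc(/C=C/c2ccc(O[Si](C)(C)C(C)(C)C)cc2)oc1=O | intermediate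
14 | 3-{(1S,2S)-2-[3,4-bis(TBS-oxy)phenyl]-2-hydroxy-1-[2-oxo-4-(TMSE-oxy)-2H-pyran-6-yl]ethyl}-4-methoxy-6-{(E)-2-[4-(TBS-oxy)phenyl]ethenyl}-2H-pyran-2-one (not isolated) | O=c1cc(OCC[Si](C)(C)C)cc([C@@H](c2c(OC)cc(/C=C/c3ccc(O[Si](C)(C)C(C)(C)C)cc3)oc2=O)[C@H](O)c2ccc(O[Si](C)(C)C(C)(C)C)c(O[Si](C)(C)C(C)(C)C)c2)o1 | intermediate
15 | (2S,3S)-2-[3,4-bis(TBS-oxy)phenyl]-6-{(E)-2-[4-(TBS-oxy)phenyl]ethenyl}-3-[2-oxo-4-(TMSE-oxy)-2H-pyran-6-yl]-2,3-dihydro-4H-furo[3,2-c]pyran-4-one | O=c1cc(OCC[Si](C)(C)C)cc([C@H]2c3c(cc(/C=C/c4ccc(O[Si](C)(C)C(C)(C)C)cc4)oc3=O)O[C@@H]2c2ccc(O[Si](C)(C)C(C)(C)C)c(O[Si](C)(C)C(C)(C)C)c2)o1 | intermediate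
16 | (2S,3S)-2-(3,4-dihydroxyphenyl)-3-(4-hydroxy-2-oxo-2H-pyran-6-yl)-6-[(E)-2-(4-hydroxyphenyl)ethenyl]-2,3-dihydro-4H-furo[3,2-c]pyran-4-one | O=c1cc(O)cc([C@H]2c3c(cc(/C=C/c4ccc(O)cc4)oc3=O)O[C@@H]2c2ccc(O)c(O)c2)o1 | target

**Step count and risks**

Total step count: 10. Longest linear sequence: 8 steps (steps 3 to 10 from 1; equally steps 1, 2 and 5 to 10).

Steps most likely to fail:

1. Step 9. The hydride transfer may fail to discriminate between the two interconverting enantiomers of the ketone, because both groups on C3 are flat heteroaryl rings; the mismatched reduction would lead to the cis ring. The enol of the ketone may also close onto C7a with loss of methanol (aromatisation to the furan), and the base stage may open the new ring by β-elimination at C3. Fallback: it sets out from 10 (with aldehyde 11) and comes back at 15. Lithiation of 10 with LiN(SiMe3)2 in THF at −78 °C, addition of 11 and warming to 0 °C should let the lithium aldolate close onto C7a in the same flask. The aldol addition is reversible, methoxide loss is not, and the trans ring closes faster. This should give the racemate, that is 15 together with the (2R,3R)-enantiomer of 15 F1. Preparative chromatography on a chiral stationary phase should then deliver 15 for step 10.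

2. Step 8. The strongly enolised ketone may cyclise through its enol oxygen onto C7a with loss of methanol during oxidation or handling, or the periodinane may oxidise the acidic methine. Fallback: it sets out from 9 and comes back at 15, so that no leaving group sits on C7a while the ketone exists. Double deprotonation of 9 (LiN(iPr)2, 2.2 equiv, THF, −78 °C) and addition to 11 should give the free-enol aldol adduct F2. MnO2 in CH2Cl2 should oxidise the benzylic carbinol to the free-enol ketone F3. Transfer hydrogenation with dynamic kinetic resolution (RuCl[(S,S)-TsDPEN](p-cymene), HCO2H/Et3N) should give the (1S,2S)-hydroxy enol F4. TsCl and Et3N should sulfonylate only the acidic enol oxygen to the 4-tosylate F5, which is not isolated and should close with DBU by the same addition–elimination at C7a to give 15.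

3. Step 10. Fluoride that is too basic may ionise the para-phenol of the catechol and expel the ring-B oxygen from C2 (quinone-methide ring opening and re-closure), eroding the trans configuration; buffered fluoride may also cleave the TMSE ether incompletely. Fallback: it sets out from 15 and comes back at 16 by unmasking in two non-basic stages. TFA in CH2Cl2 at 0 °C should cleave only the TMSE ether (acidolysis with β-silyl fragmentation) to the ring-C enol tris(silyl ether) F6. Et3N·3HF in THF should then remove the three aryl silyl ethers under weakly acidic conditions to give 16.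

**Further compounds**

F1 | step 9 | (2R,3R)-enantiomer of 15 | O=c1cc(OCC[Si](C)(C)C)cc([C@@H]2c3c(cc(/C=C/c4ccc(O[Si](C)(C)C(C)(C)C)cc4)oc3=O)O[C@H]2c2ccc(O[Si](C)(C)C(C)(C)C)c(O[Si](C)(C)C(C)(C)C)c2)o1
F2 | step 8 | 3-{2-[3,4-bis(TBS-oxy)phenyl]-2-hydroxy-1-[2-oxo-4-(TMSE-oxy)-2H-pyran-6-yl]ethyl}-4-hydroxy-6-{(E)-2-[4-(TBS-oxy)phenyl]ethenyl}-2H-pyran-2-one (mixture of stereoisomers) | OC(c1ccc(O[Si](C)(C)C(C)(C)C)c(O[Si](C)(C)C(C)(C)C)c1)C(c1cc(OCC[Si](C)(C)C)cc(=O)o1)c1c(O)cc(/C=C/c2ccc(O[Si](C)(C)C(C)(C)C)cc2)oc1=O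
F3 | step 8 | 3-{2-[3,4-bis(TBS-oxy)phenyl]-2-oxo-1-[2-oxo-4-(TMSE-oxy)-2H-pyran-6-yl]ethyl}-4-hydroxy-6-{(E)-2-[4-(TBS-oxy)phenyl]ethenyl}-2H-pyran-2-one (racemic) | O=C(c1ccc(O[Si](C)(C)C(C)(C)C)c(O[Si](C)(C)C(C)(C)C)c1)C(c1cc(OCC[Si](C)(C)C)cc(=O)o1)c1c(O)cc(/C=C/c2ccc(O[Si](C)(C)C(C)(C)C)cc2)oc1=O
F4 | step 8 | 3-{(1S,2S)-2-[3,4-bis(TBS-oxy)phenyl]-2-hydroxy-1-[2-oxo-4-(TMSE-oxy)-2H-pyran-6-yl]ethyl}-4-hydroxy-6-{(E)-2-[4-(TBS-oxy)phenyl]ethenyl}-2H-pyran-2-one | O=c1cc(OCC[Si](C)(C)C)cc([C@@H](c2c(O)cc(/C=C/c3ccc(O[Si](C)(C)C(C)(C)C)cc3)oc2=O)[C@H](O)c2ccc(O[Si](C)(C)C(C)(C)C)c(O[Si](C)(C)C(C)(C)C)c2)o1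
F5 | step 8 | 3-{(1S,2S)-2-[3,4-bis(TBS-oxy)phenyl]-2-hydroxy-1-[2-oxo-4-(TMSE-oxy)-2H-pyran-6-yl]ethyl}-2-oxo-6-{(E)-2-[4-(TBS-oxy)phenyl]ethenyl}-2H-pyran-4-yl 4-methylbenzenesulfonate | O=c1cc(OCC[Si](C)(C)C)cc([C@@H](c2c(OS(=O)(=O)c3ccc(C)cc3)cc(/C=C/c3ccc(O[Si](C)(C)C(C)(C)C)cc3)oc2=O)[C@H](O)c2ccc(O[Si](C)(C)C(C)(C)C)c(O[Si](C)(C)C(C)(C)C)c2)o1
F6 | step 10 | (2S,3S)-2-[3,4-bis(TBS-oxy)phenyl]-3-(4-hydroxy-2-oxo-2H-pyran-6-yl)-6-{(E)-2-[4-(TBS-oxy)phenyl]ethenyl}-2,3-dihydro-4H-furo[3,2-c]pyran-4-one | O=c1cc(O)cc([C@H]2c3c(cc(/C=C/c4ccc(O[Si](C)(C)C(C)(C)C)cc4)oc3=O)O[C@@H]2c2ccc(O[Si](C)(C)C(C)(C)C)c(O[Si](C)(C)C(C)(C)C)c2)o1
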